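**Retrosynthetic overview**
1. Target 21 is the C2-symmetric head-to-head [2+2] dimer of enol lactone 20 (bonds C8–C8' and C9–C9', both made on the α faces). One lindenane monomer is therefore made and dimerised by light at the end.
2. The plan rests on one feature of the monomer. Ring B (C5–C6–C7–C8–C9–C10) and the butenolide (O–C8–C7=C11(C13H3)–C12=O) are fused along C7–C8, and the lactone ring is atom for atom an aldehyde (C8=O), a methyl-capped alkyne (C7≡C11) and one CO (C12).
3. Cutting C7–C8, C11–C12 and C12–O in the 8,9-dihydro monomer 17 removes both rings at once. This leaves yne-aldehyde 16, a bicyclo[3.1.0]hexane (cyclopropane C1–C2–C3 plus ring A) with trans arms on C5 and C10.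
4. Compound 16 is built on enantiopure ketone 1: C14 by cuprate addition and re-oxidation, the C9–C8 arm by conjugate addition anti to the cyclopropane, C6–C7≡C11–C13 by alkylation, H5 by α-face protonation, and C15 by methylenation.
5. Ring order: cyclopropane and ring A (present in 1), then ring B and the lactone together (step 8), then the cyclobutane (step 11).

Key step: step 8

Remark on numbering: lindenane numbering is used throughout (cyclopropane C1–C2–C3; ring A C1–C3–C4–C5–C10; C14 = methyl on C10; C15 = methylene on C4). β is the face of ring A that carries C2 and C14; α is the opposite face.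
Assumption: ketone 1 is bought as the single (1S,5R) enantiomer, 6 and 9 are catalogue reagents, and Mo(CO)3(DMF)3 is prepared beforehand from Mo(CO)6 in DMF.

**Step 1**
Reactants: 1 (1S,5R)-bicyclo[3.1.0]hexan-2-one
Product: 3 (1S,5S)-bicyclo[3.1.0]hex-3-en-2-one, via TMS enol ether 2 (not isolated)
Conditions: LiN(iPr)2, Me3SiCl (in situ quench), THF, −78 °C; then Pd(OAc)2, MeCN, rt, dark
Reagents that add atoms: chlorotrimethylsilane, C[Si](C)(C)Cl (silyl group stays only in 2)
Why: Only C5 can be enolised because C3 is a cyclopropane bridgehead, so silylation followed by Saegusa–Ito oxidation (enolate of divalent palladium, then β-hydride elimination) should give the enone without touching the two ring-fusion stereocentres.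

**Step 2**
Reactants: 3 (1S,5S)-bicyclo[3.1.0]hex-3-en-2-one
Product: 5 (1S,5R)-4-methylbicyclo[3.1.0]hex-3-en-2-one, via TMS enol ether 4 (not isolated)
Conditions: Me2CuLi (MeLi, CuI), Me3SiCl, Et2O, −78 °C; then Pd(OAc)2, MeCN, rt, dark
Reagents that add atoms: lithium dimethylcuprate, [Li+].C[Cu-]C (CH3 = C14); chlorotrimethylsilane, C[Si](C)(C)Cl (silyl group stays only in 4)
Why: Silyl-chloride-accelerated organocuprate 1,4-addition followed by a second Saegusa–Ito oxidation is the standard β-alkylation of an enone, and the transient C10 centre of 4 (methyl anti to the cyclopropane) is erased when C5=C10 is re-formed.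

**Step 3**
Reactants: 5 (1S,5R)-4-methylbicyclo[3.1.0]hex-3-en-2-one; 6 1-(tert-butyldimethylsilyloxy)-1-methoxyethene
Product: 8 methyl 2-[(1R,2S,5S)-2-methyl-4-oxobicyclo[3.1.0]hexan-2-yl]acetate, via TBS enol ether 7 (not isolated)
Conditions: 6, LiClO4 (5 M in Et2O), rt; then 1 M HCl, THF, 0 °C
Reagents that add atoms: 1-(tert-butyldimethylsilyloxy)-1-methoxyethene, C=C(OC)O[Si](C)(C)C(C)(C)C
Why: This is a Mukaiyama–Michael addition, which in concentrated ethereal LiClO4 reaches hindered β,β-disubstituted enones under nearly neutral conditions that spare the acid-labile bicyclohexenone, and the ketene acetal attacks C10 on the α face, anti to the vicinal cyclopropane CH2, so that C9 ends α and C14 β as in the target.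

**Step 4**
Reactants: 8 methyl 2-[(1R,2S,5S)-2-methyl-4-oxobicyclo[3.1.0]hexan-2-yl]acetate; 9 1-bromo-2-butyne
Product: 11 methyl 2-[3-(but-2-ynyl)-2-methyl-4-oxobicyclo[3.1.0]hexan-2-yl]acetate (both C5 epimers), via potassium enolate 10 (not isolated)
Conditions: KN(SiMe3)2, THF, −78 °C; then 9, DMPU, −78 → −20 °C
Reagents that add atoms: 1-bromo-2-butyne, CC#CCBr; potassium bis(trimethylsilyl)amide, C[Si](C)(C)[N-][Si](C)(C)C.[K+] (K+ stays only in 10)
Why: In this SN2 enolate alkylation with a reactive propargylic bromide the amide base removes only a C5 proton (the ester is less acidic and C3 is a bridgehead), and the C5 configuration is deliberately not relied on, because the β face is screened by C14 and the endo hydrogen of C2 and the α face by the C9 arm, so a carbon electrophile should give a mixture rich in the unwanted epimer.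

**Step 5**
Reactants: 11 methyl 2-[3-(but-2-ynyl)-2-methyl-4-oxobicyclo[3.1.0]hexan-2-yl]acetate (both C5 epimers)
Product: 13 methyl 2-[(1R,2S,3R,5S)-3-(but-2-ynyl)-2-methyl-4-oxobicyclo[3.1.0]hexan-2-yl]acetate (H5 α, C6 β), via potassium enolate 12 (not isolated)
Conditions: KN(SiMe3)2, THF, −78 → 0 °C; recool, cannulate into t-BuCO2H, THF, −78 °C
Reagents that add atoms: potassium bis(trimethylsilyl)amide, C[Si](C)(C)[N-][Si](C)(C)C.[K+] (K+ stays only in 12)
Why: In this stereoconvergent deprotonation and kinetic protonation both epimers give one planar C4–C5 enolate, and the bulky acid should reach C5 from the α face, because the β face carries C14 plus the endo hydrogen of C2 while the α arm can turn its ester away, which pushes C6 to the β face (arms trans) and gives the epimer that also has C6 cis to the smaller C10 substituent, so equilibration does not work against it.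

**Step 6**
Reactants: 13 methyl 2-[(1R,2S,3R,5S)-3-(but-2-ynyl)-2-methyl-4-oxobicyclo[3.1.0]hexan-2-yl]acetate
Product: 14 methyl 2-[3-(but-2-ynyl)-2-methyl-4-methylidenebicyclo[3.1.0]hexan-2-yl]acetate (all centres as in 13)
Conditions: Zn, CH2Br2, TiCl4 (reagent pre-formed in THF, 5 °C), CH2Cl2, 0 °C → rt
Reagents that add atoms: dibromomethane, BrCBr (CH2 = C15)
Why: The Takai–Lombardo methylenation uses a weakly basic gem-dimetallic reagent that converts hindered, enolisable ketones into methylene compounds without α-epimerisation and leaves esters and internal alkynes alone, which a basic Wittig ylide would not guarantee at C5.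

**Step 7**
Reactants: 14 methyl 2-[3-(but-2-ynyl)-2-methyl-4-methylidenebicyclo[3.1.0]hexan-2-yl]acetate
Product: 16 2-[3-(but-2-ynyl)-2-methyl-4-methylidenebicyclo[3.1.0]hexan-2-yl]acetaldehyde (yne-aldehyde; C9 arm α, C6 arm β), via aluminium hemiacetal 15 (not isolated)
Conditions: iBu2AlH (1.1 equiv), CH2Cl2, −78 °C; MeOH, then aq. potassium sodium tartrate
Reagents that add atoms: diisobutylaluminium hydride, CC(C)C[AlH]CC(C)C (aluminium group stays only in 15)
Why: In this partial reduction of a methyl ester at −78 °C the hindered tetrahedral aluminium hemiacetal next to the quaternary C10 survives until the quench, and neither the alkyne nor the alkene is hydroaluminated at this temperature.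

**Step 8**
Reactants: 16 2-[3-(but-2-ynyl)-2-methyl-4-methylidenebicyclo[3.1.0]hexan-2-yl]acetaldehyde
Product: 17 8βH-lindena-4(15),7(11)-dien-12,8-olide (8,9-dihydro monomer)
Conditions: Mo(CO)3(DMF)3 (1.5 equiv), THF, rt, Ar
Reagents that add atoms: carbon monoxide, delivered as a ligand of Mo(CO)3(DMF)3, [C-]#[O+] (C12 and its carbonyl O)
Why: Loss of the labile DMF ligands lets zerovalent molybdenum bind the C7≡C11 alkyne and the C8=O group; oxidative cyclisation gives an oxamolybdacyclopentene (C7–C8), a CO ligand migrates into the Mo–C11 bond (C11–C12) and reductive elimination closes C12–O. This is the intramolecular hetero-Pauson–Khand reaction, a carbonylative (2+2+1) cycloaddition established for 1,7-yne-aldehydes with methyl-capped alkynes, which give cyclohexane-fused α-methylbutenolides at room temperature with this reagent. Ring B closes as a six-membered ring by C7–C8 bond formation across the four-atom tether C6–C5–C10–C9 (exo with respect to the alkyne), and the lactone closes as the five-membered (2+2+1) ring assembled on the metal. The trans ring fusion is carried in from C5 and C10; the only new stereocentre, C8, should be set by a chair-like tether in which the C8–O bond lies pseudo-equatorial and nearly coplanar with the metallacycle, so that H8 is axial and β, and this centre is erased in step 10 in any case. The step needs chemoselectivity for the aldehyde–alkyne pair: the C4=C15 alkene is linked to the alkyne only through C5–C6, so an all-carbon closure would require a four-membered ring, and the mild temperature avoids alkene migration, aldehyde decarbonylation and opening of the vinylcyclopropane.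

**Step 9**
Reactants: 17 8βH-lindena-4(15),7(11)-dien-12,8-olide
Product: 18 12-(tert-butyldimethylsilyloxy)furan of the monomer (furan O–C8=C7–C11=C12)
Conditions: TBSOTf, Et3N (excess), CH2Cl2, 0 °C; filtration through Et3N-deactivated silica
Reagents that add atoms: tert-butyldimethylsilyl triflate, CC(C)(C)[Si](C)(C)OS(=O)(=O)C(F)(F)F
Why: Soft enolisation of the butenolide (silyl triflate and amine) removes the γ-proton at C8 rather than one at C6 because only that path gives the aromatic 2-silyloxyfuran, and the excess amine protects the vinylcyclopropane from acid.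

**Step 10**
Reactants: 18 12-(tert-butyldimethylsilyloxy)furan of the monomer
Product: 20 lindena-4(15),7(11),8-trien-12,8-olide (enol lactone monomer), via 8-bromobutenolide 19 (not isolated)
Conditions: NBS (1.0 equiv), THF, −78 °C; then Et3N, −78 → 0 °C, dark
Reagents that add atoms: N-bromosuccinimide, O=C1CCC(=O)N1Br (Br stays only in 19)
Why: Electrophilic γ-bromination of a 2-silyloxyfuran followed by amine-induced dehydrobromination is a known entry to γ-alkylidene butenolides, the electron-rich furan outcompetes C4=C15 for one equivalent of NBS at −78 °C, and the tertiary C8 bromide can lose HBr only towards C9, its sole neighbouring C–H.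

**Step 11**
Reactants: 20 lindena-4(15),7(11),8-trien-12,8-olide (two molecules)
Product: 21 target, head-to-head α,α-dimer with cyclobutane C8–C9–C9'–C8'
Conditions: hν (medium-pressure Hg lamp, Pyrex), degassed hexane, concentrated solution, rt
Reagents that add atoms: none
Why: In this [2+2] photodimerisation of a conjugated enol lactone, first bonding between the two C9 termini leaves two C8 radicals stabilised by oxygen and by the C7=C11 allyl system, which accounts for head-to-head union, and both partners react on the α face, anti to the axial C14 methyl next to C9, so that C8, C9, C8' and C9' (lactone O and H9 β, new bonds α) arise as in the C2-symmetric target.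

**Compound list**
1 | (1S,5R)-bicyclo[3.1.0]hexan-2-one | O=C1[C@H]2C[C@H]2CC1 | starting material
2 | 2-(trimethylsilyloxy)bicyclo[3.1.0]hex-2-ene, ring-fusion centres as in 1 | C[Si](C)(C)OC1[C@H]2C[C@H]2CC=1 | intermediate
3 | (1S,5S)-bicyclo[3.1.0]hex-3-en-2-one | O=C1[C@H]2C[C@H]2C=C1 | intermediate
4 | 4-methyl-2-(trimethylsilyloxy)bicyclo[3.1.0]hex-2-ene, methyl anti to the cyclopropane CH2 | C[Si](C)(C)OC1[C@H]2C[C@H]2[C@H](C)C=1 | intermediate
5 | (1S,5R)-4-methylbicyclo[3.1.0]hex-3-en-2-one | O=C1[C@H]2C[C@H]2C(C)=C1 | intermediate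
6 | 1-(tert-butyldimethylsilyloxy)-1-methoxyethene | C=C(OC)O[Si](C)(C)C(C)(C)C | starting material
7 | methyl 2-[4-(tert-butyldimethylsilyloxy)-2-methylbicyclo[3.1.0]hex-3-en-2-yl]acetate, acetate arm α, methyl β | CC(C)(C)[Si](C)(C)OC1[C@H]2C[C@H]2[C@@](CC(=O)OC)(C)C=1 | intermediate
8 | methyl 2-[(1R,2S,5S)-2-methyl-4-oxobicyclo[3.1.0]hexan-2-yl]acetate (arm anti, methyl syn to the cyclopropane CH2) | O=C1[C@H]2C[C@H]2[C@@](CC(=O)OC)(C)C1 | intermediate
9 | 1-bromo-2-butyne | CC#CCBr | starting material
10 | potassium C4–C5 enolate of 8 | [K+].[O-]C1[C@H]2C[C@H]2[C@@](CC(=O)OC)(C)C=1 | intermediate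
11 | methyl 2-[3-(but-2-ynyl)-2-methyl-4-oxobicyclo[3.1.0]hexan-2-yl]acetate, mixture of C5 epimers (C5 left open) | O=C1[C@H]2C[C@H]2[C@@](CC(=O)OC)(C)C1CC#CC | intermediate
12 | potassium C4–C5 enolate of 11 | [K+].[O-]C1[C@H]2C[C@H]2[C@@](CC(=O)OC)(C)C=1CC#CC | intermediate
13 | methyl 2-[(1R,2S,3R,5S)-3-(but-2-ynyl)-2-methyl-4-oxobicyclo[3.1.0]hexan-2-yl]acetate (H5 α, butynyl β, trans to the acetate arm) | O=C1[C@H]2C[C@H]2[C@@](CC(=O)OC)(C)[C@H]1CC#CC | intermediate
14 | methyl 2-[3-(but-2-ynyl)-2-methyl-4-methylidenebicyclo[3.1.0]hexan-2-yl]acetate, centres as in 13 | C=C1[C@H]2C[C@H]2[C@@](CC(=O)OC)(C)[C@H]1CC#CC | intermediate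
15 | diisobutylaluminium methyl hemiacetal of 16 (hemiacetal carbon unassigned) | C=C1[C@H]2C[C@H]2[C@@](CC(OC)O[Al](CC(C)C)CC(C)C)(C)[C@H]1CC#CC | intermediate
16 | 2-[3-(but-2-ynyl)-2-methyl-4-methylidenebicyclo[3.1.0]hexan-2-yl]acetaldehyde, C9 arm α, C6 arm β, C14 β | C=C1[C@H]2C[C@H]2[C@@](CC=O)(C)[C@H]1CC#CC | intermediate
17 | 8βH-lindena-4(15),7(11)-dien-12,8-olide (trans-fused rings A and B, lactone O α at C8) | C=C1[C@H]2C[C@H]2[C@@]2(C)[C@H]1CC1=C(C)C(=O)O[C@H]1C2 | intermediate
18 | 12-(tert-butyldimethylsilyloxy)-8,12-epoxylindena-4(15),7,11-triene (2-silyloxyfuran) | C=C1[C@H]2C[C@H]2[C@@]2(C)[C@H]1Cc1c(C)c(O[Si](C)(C)C(C)(C)C)oc1C2 | intermediate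
19 | 8α-bromolindena-4(15),7(11)-dien-12,8-olide | C=C1[C@H]2C[C@H]2[C@@]2(C)[C@H]1CC1=C(C)C(=O)O[C@]1(Br)C2 | intermediate
20 | lindena-4(15),7(11),8-trien-12,8-olide | C=C1[C@H]2C[C@H]2[C@@]2(C)[C@H]1CC1=C(C)C(=O)OC1=C2 | intermediate
21 | C2-symmetric head-to-head dimer of 20, cyclobutane C8–C9–C9'–C8', new bonds α, lactone O and H9 β | C=C1[C@H]2C[C@H]2[C@@]2(C)[C@H]1CC1=C(C)C(=O)O[C@]13[C@H]2[C@H]1[C@@]2(C)[C@@H]4C[C@@H]4C(=C)[C@@H]2CC2=C(C)C(=O)O[C@@]213 | target

**Total step count:** 11
**Longest linear sequence:** 11 steps (1 → 21)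

**Steps most likely to fail**

**Step 8.**
- Risk: the oxidative cyclisation may be sluggish. Ring A is held nearly flat by the cyclopropane and the exocyclic alkene, and the two trans arms must be drawn into a strained trans-fused six-membered ring. Decarbonylation or self-condensation of the aldehyde could then take over.
- Fallback: the same three bonds are made one after another, from 16 back to 17.
- Stoichiometric Cp2Ti(PMe3)2 in THF couples alkyne and aldehyde to the oxatitanacyclopentene F1. This oxidative coupling is driven much harder because a Ti–O bond is formed.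
- Iodinolysis (I2, −78 °C) and aqueous work-up give the (Z)-iodoethylidene cyclohexanol F2, with C7–C8 in place and C11–I cis to the C8 hydroxyl.
- Carbonylative lactonisation with PdCl2(PPh3)2, CO (1 atm) and K2CO3 in DMF then forms C11–C12 and C12–O and rejoins the route at 17.

**Step 5.**
- Risk: facial selectivity in the protonation of enolate 12 may be poor, or C5 may re-equilibrate during work-up or methylenation.
- Fallback: C5 is set only after ring B exists, from 11 (either epimer) back to 17.
- KN(SiMe3)2 and PhNTf2 give the C4–C5 enol triflate F3.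
- Negishi coupling with Me3SiCH2ZnCl and Pd(PPh3)4 gives the allylsilane ester F4, in which C5 is sp2.
- Reduction with iBu2AlH at −78 °C gives the allylsilane aldehyde F5.
- The same Mo(CO)3(DMF)3 closure gives the tricyclic allylsilane butenolide F6.
- Protodesilylation (CF3CO2H, CH2Cl2, −40 °C; SE2' protonation at C5 with loss of silicon) creates C4=C15 and H5 together. It does so on a tricycle whose C9 is tied back into ring B, so that C14 and the cyclopropane leave only the α face of C5 open. The route is rejoined at 17.

**Step 3.**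
- Risk: the ketene acetal may fail to add at the hindered β-carbon, or the Lewis-acidic medium may open and aromatise the bicyclohexenone.
- Fallback: an organocopper donor is used instead, from 5 back to 8.
- CH2=CHMgBr with CuBr·SMe2 in THF at −40 °C, with the same approach anti to the cyclopropane, gives the vinyl ketone F7.
- Exhaustive hydroboration–oxidation (9-BBN; then H2O2, NaOH) gives the diol F8.
- CrO3/H2SO4 in acetone oxidises both carbinols to the keto acid F9.
- MeI with K2CO3 in DMF gives 8.

**Further compounds**
F1 | step 8 | oxatitanacyclopentene from 16 (Cp rings drawn σ-bonded) | C=C1[C@H]2C[C@H]2[C@@]2(C)[C@H]1CC1=C(C)[Ti](C3C=CC=C3)(C3C=CC=C3)O[C@H]1C2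
F2 | step 8 | (Z)-7-(1-iodoethylidene) ring-B alcohol, 8α-OH, iodine cis to C8 | C=C1[C@H]2C[C@H]2[C@@]2(C)[C@H]1C/C(=C(\C)I)[C@@H](O)C2
F3 | step 5 | C4–C5 enol triflate of 11 | O=S(=O)(OC1[C@H]2C[C@H]2[C@@](CC(=O)OC)(C)C=1CC#CC)C(F)(F)F
F4 | step 5 | methyl ester with C4=C5 and C4–CH2SiMe3 (allylsilane ester) | C[Si](C)(C)CC1[C@H]2C[C@H]2[C@@](CC(=O)OC)(C)C=1CC#CC
F5 | step 5 | allylsilane yne-aldehyde | C[Si](C)(C)CC1[C@H]2C[C@H]2[C@@](CC=O)(C)C=1CC#CC
F6 | step 5 | 15-(trimethylsilyl)lindena-4,7(11)-dien-12,8-olide (tricyclic allylsilane butenolide) | C[Si](C)(C)CC1[C@H]2C[C@H]2[C@@]2(C)C=1CC1=C(C)C(=O)O[C@H]1C2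
F7 | step 3 | 4-methyl-4-vinylbicyclo[3.1.0]hexan-2-one, vinyl α, methyl β | O=C1[C@H]2C[C@H]2[C@@](C=C)(C)C1
F8 | step 3 | 4-(2-hydroxyethyl)-4-methylbicyclo[3.1.0]hexan-2-ol (carbinol centre unassigned) | OC1[C@H]2C[C@H]2[C@@](CCO)(C)C1
F9 | step 3 | 2-(2-methyl-4-oxobicyclo[3.1.0]hexan-2-yl)acetic acid, centres as in 8 | O=C1[C@H]2C[C@H]2[C@@](CC(=O)O)(C)C1
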